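The constants of the steps in solution close a ring, and the solid substrate feeds that ring through its solubility.

    target ⇌ isomer of the product A (K1 = 0.30, k1 = 2.7 h⁻¹)
    isomer of the product A ⇌ isomer of the product B (K2 = 2.8, k2 = 0.12 h⁻¹)
    isomer of the product B ⇌ starting material (k3 = 3.6 h⁻¹)
    starting material ⇌ target (K4 = 1.9, k4 = 0.43 h⁻¹)
    solid substrate ⇌ starting material, rate k5*(cs5 - [starting material]) while solid is left; crystals form when [starting material] > cs5 (cs5 = 30 mM, k5 = 2.3 h⁻¹)

solid substrate 0.86 M; time 15 h

- given per volume of solution although it is solid: solid substrate
- at the start none of the solid substrate is in solution
- run time (flask): 15 h

1. target at 15 h, in percent of the solid substrate charged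
2. the change that raises the amount of target at 15 h, in percent of the solid substrate charged most ("none" if none brings more than 2 percentage points) (Saturday's / Tuesday's / none)
3. amount of target at 15 h, in percent of the solid substrate charged, after Tuesday's

- Saturday's: doubling the dissolution coefficient of step 5, all else as stated
- Tuesday's: doubling the solubility in step 5, all else as stated

I write the balance of the solid substrate: what leaves the solid stands as the dissolved forms, and at rest beside crystals c(starting material) equals the solubility 30 mM, so c(target) stands at 57.0 mM, its saturation ceiling, the solubility times the equilibrium constant 1.9 of the step from starting material to target, which is 6.63% of this flask's charge. All dissolved forms together then hold 152 mM, less than the charge of 0.86 M, so crystals remain. How near the target comes by 15 h my reckoning does not reach, and I commit to a value a little below the ceiling. Into a solution kept empty, with solid never running out, step 5 can deliver 120% of the charge by then, more than the 17.7% that the dissolved forms hold at rest, so I expect Saturday's change to stay below 2 percentage points, whereas Tuesday's lifts the ceiling to 13.3% of the charge.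

The forecast gives 5.9%, names Tuesday's and gives 11.8% after it, on the ground that “doubling the solubility roughly doubles the target”.

The flask gives 5.91%; Saturday's change brings 0.22 points, Tuesday's brings 5.9 points and reaches 11.8%, so the answer is Tuesday's.

By 15.0 h this flask has drawn 16.5% of its charge out of the solid, less than the 120% that step 5 can deliver into a solution kept empty, and 83.5% still stands as solid. Its target has reached 89.1% of the ceiling. The target at 15 h, in percent of the charge, has moved by 5 points when the charge of this flask is lowered to 0.466 M. In the neighbour flask with 0.21 M of solid substrate, the same ceiling is 27.1% of the charge, 32.3% stands as solid, and the target reads 24.2%, which is 50.8 mM against 50.8 mM in the first flask.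

The constants were chosen freely; what happens was integrated by code.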